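**Assumption:** ethyl (R)-4-chloro-3-hydroxybutanoate (a bulk chiral intermediate) is taken as the cheap chiral purchase; the carbinol centre of 11 and the open/hemiketal forms of 26 are stereochemically irrelevant. The route is a paper design and has not been run.

## Retrosynthetic overview

1. Target 29 ⇐ hydroquinone/quinone redox and oxidation of the side-chain carbinol ⇐ hydroxy ketone 26 ⇐ cis-fused δ-lactone 17 + allylbarium from aryl chloride 24 (α-selective acylation).
2. Lactone 17 ⇐ ring hydrogenation of 16 ⇐ tethered orthoester Claisen [3,3] of cis-diol 13. This forms the ring C–CH2 bond and the second quaternary centre.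
3. Diol 13 ⇐ Luche reduction of cyclopentenone 12 ⇐ Stork–Danheiser sequence on 1,3-dione 9 ⇐ Dieckmann-type closure of keto ester 8.
4. First quaternary centre ⇐ two Fráter–Seebach alkylations (Me, then allyl) of β-hydroxy ester 4. Its carbinol, bought in 1, later becomes the C=O of the prenyl ketone.
5. Ring order: cyclopentane (Dieckmann), then the temporary δ-lactone (Claisen); the arene is bought.

## Route

Step 1
Reactants: 1 ethyl (3R)-4-chloro-3-hydroxybutanoate
Product: 2 ethyl 2-[(2R)-oxiran-2-yl]acetate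
Conditions: Ag2O, MeCN, 60 °C, dark
Reagents that add atoms: none
Why: Silver-assisted intramolecular Williamson closure of the chlorohydrin leaves the C–O stereocentre untouched and avoids base-induced elimination to the hydroxycrotonate.

Step 2
Reactants: 2 ethyl 2-[(2R)-oxiran-2-yl]acetate; 3 (2-methylprop-1-en-1-yl)magnesium bromide
Product: 4 ethyl (3S)-3-hydroxy-6-methylhept-5-enoate
Conditions: CuI (10 mol%), THF, −40 → −20 °C
Reagents that add atoms: none
Why: Cu-catalysed Grignard opening of the terminal epoxide at CH2 (SN2) installs the prenyl unit; the carbinol is unchanged (descriptor changes only by priority).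

Step 3
Reactants: 4 ethyl (3S)-3-hydroxy-6-methylhept-5-enoate
Product: 5 ethyl (2S,3S)-3-hydroxy-2,6-dimethylhept-5-enoate
Conditions: LDA (2.2 equiv), THF, −78 → −20 °C; MeI, −78 → 0 °C
Reagents that add atoms: iodomethane, CI
Why: Fráter–Seebach alkylation: the Li-chelated dianion is methylated anti to the C-3 alkyl group, giving the anti (2S,3S) product.

Step 4
Reactants: 5 ethyl (2S,3S)-3-hydroxy-2,6-dimethylhept-5-enoate
Product: 6 ethyl (2S,3S)-3-hydroxy-2,6-dimethyl-2-(prop-2-en-1-yl)hept-5-enoate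
Conditions: LDA (2.2 equiv), THF/DMPU, −78 → −20 °C; allyl bromide, −78 → 0 °C
Reagents that add atoms: allyl bromide, C=CCBr
Why: Second Fráter–Seebach alkylation: allyl bromide enters the same face (anti to the C-3 substituent), so the order Me-then-allyl fixes the first quaternary centre.

Step 5
Reactants: 6 ethyl (2S,3S)-3-hydroxy-2,6-dimethyl-2-(prop-2-en-1-yl)hept-5-enoate
Product: 7 ethyl (2S,3S)-2,6-dimethyl-2-(prop-2-en-1-yl)-3-[(triethylsilyl)oxy]hept-5-enoate
Conditions: TESOTf, 2,6-lutidine, CH2Cl2, −78 → 0 °C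
Reagents that add atoms: triethylsilyl trifluoromethanesulfonate, CC[Si](CC)(CC)OS(=O)(=O)C(F)(F)F
Why: Silylation of the hindered carbinol blocks retro-aldol cleavage in the basic steps that follow.

Step 6
Reactants: 7 ethyl (2S,3S)-2,6-dimethyl-2-(prop-2-en-1-yl)-3-[(triethylsilyl)oxy]hept-5-enoate
Product: 8 ethyl (2S,3S)-2,6-dimethyl-2-(2-oxopropyl)-3-[(triethylsilyl)oxy]hept-5-enoate
Conditions: PdCl2 (10 mol%), Cu(OAc)2 (20 mol%), O2 (1 atm), DMA/H2O 7:1, rt
Reagents that add atoms: water, O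
Why: Tsuji–Wacker oxidation converts only the terminal alkene to the methyl ketone; the trisubstituted prenyl alkene and the silyl ether survive the acetate-buffered conditions.

Step 7
Reactants: 8 ethyl (2S,3S)-2,6-dimethyl-2-(2-oxopropyl)-3-[(triethylsilyl)oxy]hept-5-enoate
Product: 9 (4S)-4-methyl-4-[(1S)-4-methyl-1-[(triethylsilyl)oxy]pent-3-en-1-yl]cyclopentane-1,3-dione
Conditions: KOt-Bu (2.2 equiv), THF, 0 °C → rt; aq. HCl to pH 4
Reagents that add atoms: none
Why: Dieckmann-type intramolecular Claisen condensation: only the methyl-ketone enolate can close a five-membered ring on the ester, and the dione enolate drives it.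

Step 8
Reactants: 9 (4S)-4-methyl-4-[(1S)-4-methyl-1-[(triethylsilyl)oxy]pent-3-en-1-yl]cyclopentane-1,3-dione
Product: 10 (5S)-3-methoxy-5-methyl-5-[(1S)-4-methyl-1-[(triethylsilyl)oxy]pent-3-en-1-yl]cyclopent-2-en-1-one
Conditions: TMSCHN2, toluene/MeOH 4:1, 0 °C → rt
Reagents that add atoms: (trimethylsilyl)diazomethane, C[Si](C)(C)C=[N+]=[N-]
Why: Neutral diazoalkane O-methylation should favour the enol oxygen remote from the quaternary centre, leaving the C=O next to that centre (the minor regioisomer is separated).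

Step 9
Reactants: 10 (5S)-3-methoxy-5-methyl-5-[(1S)-4-methyl-1-[(triethylsilyl)oxy]pent-3-en-1-yl]cyclopent-2-en-1-one
Product: 12 (4R)-4-[(1S)-1-hydroxy-4-methylpent-3-en-1-yl]-3,4-dimethylcyclopent-2-en-1-one, via tertiary alkoxide adduct 11 (not isolated)
Conditions: MeLi, CeCl3, THF, −78 °C; then 2 M HCl, THF, rt
Reagents that add atoms: methyllithium, [Li]C
Why: Stork–Danheiser transposition: 1,2-addition to the vinylogous ester, then acid hydrolysis/dehydration gives the β-methyl enone; the same acid removes the TES group.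

Step 10
Reactants: 12 (4R)-4-[(1S)-1-hydroxy-4-methylpent-3-en-1-yl]-3,4-dimethylcyclopent-2-en-1-one
Product: 13 (1S,4R)-4-[(1S)-1-hydroxy-4-methylpent-3-en-1-yl]-3,4-dimethylcyclopent-2-en-1-ol
Conditions: NaBH4, CeCl3·7H2O, MeOH, −78 °C
Reagents that add atoms: none
Why: Luche 1,2-reduction: hydride should attack anti to the branched side chain on the quaternary carbon, placing the ring OH cis to it (substrate control from the bought carbinol via the first quaternary centre).

Step 11
Reactants: 13 (1S,4R)-4-[(1S)-1-hydroxy-4-methylpent-3-en-1-yl]-3,4-dimethylcyclopent-2-en-1-ol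
Product: 16 (1S,4aS,7aR)-4a,7a-dimethyl-1-(3-methylbut-2-en-1-yl)-4,4a,7,7a-tetrahydrocyclopenta[c]pyran-3(1H)-one, via cyclic orthoester 14 (not isolated), via cyclic ketene acetal 15 (not isolated)
Conditions: MeC(OEt)3, pivalic acid (cat.), xylene, 140 °C (−EtOH)
Reagents that add atoms: triethyl orthoacetate, CCOC(C)(OCC)OCC
Why: Johnson orthoester Claisen [3,3]: the ketene acetal tethered through the bought carbinol oxygen delivers CH2C(=O) suprafacially from the allylic C–O face, so the second quaternary centre forms cis and is locked as the cis-fused δ-lactone.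

Step 12
Reactants: 16 (1S,4aS,7aR)-4a,7a-dimethyl-1-(3-methylbut-2-en-1-yl)-4,4a,7,7a-tetrahydrocyclopenta[c]pyran-3(1H)-one
Product: 17 (1S,4aR,7aR)-4a,7a-dimethyl-1-(3-methylbut-2-en-1-yl)hexahydrocyclopenta[c]pyran-3(1H)-one
Conditions: 2-nitrobenzenesulfonylhydrazide, Et3N, CH2Cl2, rt
Reagents that add atoms: none
Why: Diimide reduction saturates the strained cis-disubstituted ring alkene much faster than the trisubstituted prenyl alkene and touches no stereocentre.

Step 13
Reactants: 18 4-methoxy-2-methylphenol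
Product: 19 2-bromo-4-methoxy-6-methylphenol
Conditions: NBS, MeCN, 0 °C
Reagents that add atoms: N-bromosuccinimide, O=C1CCC(=O)N1Br
Why: Electrophilic aromatic bromination goes ortho to the free OH, the only open position activated by the stronger donor.

Step 14
Reactants: 19 2-bromo-4-methoxy-6-methylphenol
Product: 20 1-bromo-2,5-dimethoxy-3-methylbenzene
Conditions: MeI, K2CO3, acetone, reflux
Reagents that add atoms: iodomethane, CI
Why: Williamson etherification gives the dimethyl hydroquinone ether, which tolerates the organometallic steps.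

Step 15
Reactants: 20 1-bromo-2,5-dimethoxy-3-methylbenzene; 21 2-methyl-2-vinyloxirane
Product: 23 (2E)-4-(2,5-dimethoxy-3-methylphenyl)-2-methylbut-2-en-1-ol, via aryl Grignard 22 (not isolated)
Conditions: Mg, THF, rt; CuI (10 mol%), 21, −30 °C
Reagents that add atoms: none
Why: Cu-catalysed SN2′ opening of isoprene monoxide by the aryl Grignard gives the E-trisubstituted allylic alcohol as the major isomer (minor Z removed here).

Step 16
Reactants: 23 (2E)-4-(2,5-dimethoxy-3-methylphenyl)-2-methylbut-2-en-1-ol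
Product: 24 1-[(2E)-4-chloro-3-methylbut-2-en-1-yl]-2,5-dimethoxy-3-methylbenzene
Conditions: NCS, Me2S, CH2Cl2, −20 → 0 °C
Reagents that add atoms: N-chlorosuccinimide, O=C1CCC(=O)N1Cl
Why: Corey–Kim chlorination converts the primary allylic alcohol to the chloride without allylic transposition or E/Z loss.

Step 17
Reactants: 17 (1S,4aR,7aR)-4a,7a-dimethyl-1-(3-methylbut-2-en-1-yl)hexahydrocyclopenta[c]pyran-3(1H)-one; 24 1-[(2E)-4-chloro-3-methylbut-2-en-1-yl]-2,5-dimethoxy-3-methylbenzene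
Product: 26 (4E)-6-(2,5-dimethoxy-3-methylphenyl)-1-[(1R,2R)-2-[(1S)-1-hydroxy-4-methylpent-3-en-1-yl]-1,2-dimethylcyclopentyl]-4-methylhex-4-en-2-one, via allylbarium chloride 25 (not isolated)
Conditions: BaI2, lithium biphenylide (2 equiv), THF, rt; 24, −78 °C; then 17, −78 °C; aq. NH4Cl
Reagents that add atoms: none
Why: Allylbarium reagents (Yamamoto-type) react at the unsubstituted α-carbon with retention of alkene geometry; at −78 °C the lactone should stop at the hemiketalate, so one allyl unit gives the β,γ-unsaturated ketone and frees the side-chain carbinol.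

Step 18
Reactants: 26 (4E)-6-(2,5-dimethoxy-3-methylphenyl)-1-[(1R,2R)-2-[(1S)-1-hydroxy-4-methylpent-3-en-1-yl]-1,2-dimethylcyclopentyl]-4-methylhex-4-en-2-one
Product: 27 1-[(1R,2R)-2-[(3E)-5-(2,5-dimethoxy-3-methylphenyl)-3-methyl-2-oxopent-3-en-1-yl]-1,2-dimethylcyclopentyl]-4-methylpent-3-en-1-one
Conditions: Dess–Martin periodinane, NaHCO3, CH2Cl2, 0 °C → rt
Reagents that add atoms: none
Why: Buffered Dess–Martin oxidation turns the bought carbinol (its controlling role finished) into the prenyl ketone without moving either β,γ-alkene into conjugation.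

Step 19
Reactants: 27 1-[(1R,2R)-2-[(3E)-5-(2,5-dimethoxy-3-methylphenyl)-3-methyl-2-oxopent-3-en-1-yl]-1,2-dimethylcyclopentyl]-4-methylpent-3-en-1-one
Product: 29 1-[(1R,2R)-2-[(3E)-5-(2,5-dihydroxy-3-methylphenyl)-3-methyl-2-oxopent-3-en-1-yl]-1,2-dimethylcyclopentyl]-4-methylpent-3-en-1-one, via quinone diketone 28 (not isolated)
Conditions: CAN, MeCN/H2O, 0 °C; then aq. Na2S2O4, EtOAc, rt
Reagents that add atoms: water, O
Why: CAN oxidative demethylation gives the p-quinone, and dithionite reduces it to the hydroquinone without touching ketones or alkenes.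

## Compound list

1 | ethyl (3R)-4-chloro-3-hydroxybutanoate | CCOC(=O)C[C@@H](O)CCl | starting material
2 | ethyl 2-[(2R)-oxiran-2-yl]acetate | CCOC(=O)C[C@@H]1CO1 | intermediate
3 | (2-methylprop-1-en-1-yl)magnesium bromide | CC(C)=C[Mg]Br | starting material
4 | ethyl (3S)-3-hydroxy-6-methylhept-5-enoate | CCOC(=O)C[C@@H](O)CC=C(C)C | intermediate
5 | ethyl (2S,3S)-3-hydroxy-2,6-dimethylhept-5-enoate | CCOC(=O)[C@@H](C)[C@@H](O)CC=C(C)C | intermediate
6 | ethyl (2S,3S)-3-hydroxy-2,6-dimethyl-2-(prop-2-en-1-yl)hept-5-enoate | CCOC(=O)[C@@](C)(CC=C)[C@@H](O)CC=C(C)C | intermediate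
7 | ethyl (2S,3S)-2,6-dimethyl-2-(prop-2-en-1-yl)-3-[(triethylsilyl)oxy]hept-5-enoate | CCOC(=O)[C@@](C)(CC=C)[C@@H](O[Si](CC)(CC)CC)CC=C(C)C | intermediate
8 | ethyl (2S,3S)-2,6-dimethyl-2-(2-oxopropyl)-3-[(triethylsilyl)oxy]hept-5-enoate | CCOC(=O)[C@@](C)(CC(C)=O)[C@@H](O[Si](CC)(CC)CC)CC=C(C)C | intermediate
9 | (4S)-4-methyl-4-[(1S)-4-methyl-1-[(triethylsilyl)oxy]pent-3-en-1-yl]cyclopentane-1,3-dione | CC(C)=CC[C@H](O[Si](CC)(CC)CC)[C@]1(C)CC(=O)CC1=O | intermediate
10 | (5S)-3-methoxy-5-methyl-5-[(1S)-4-methyl-1-[(triethylsilyl)oxy]pent-3-en-1-yl]cyclopent-2-en-1-one | CC(C)=CC[C@H](O[Si](CC)(CC)CC)[C@]1(C)CC(OC)=CC1=O | intermediate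
11 | (5S)-3-methoxy-1,5-dimethyl-5-[(1S)-4-methyl-1-[(triethylsilyl)oxy]pent-3-en-1-yl]cyclopent-2-en-1-ol (as lithium alkoxide, C-1 epimers) | CC(C)=CC[C@H](O[Si](CC)(CC)CC)[C@]1(C)CC(OC)=CC1(C)O | intermediate
12 | (4R)-4-[(1S)-1-hydroxy-4-methylpent-3-en-1-yl]-3,4-dimethylcyclopent-2-en-1-one | CC(C)=CC[C@H](O)[C@]1(C)CC(=O)C=C1C | intermediate
13 | (1S,4R)-4-[(1S)-1-hydroxy-4-methylpent-3-en-1-yl]-3,4-dimethylcyclopent-2-en-1-ol (ring OH cis to the side chain) | CC(C)=CC[C@H](O)[C@]1(C)C[C@H](O)C=C1C | intermediate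
14 | 3-ethoxy-3,6,7-trimethyl-5-(3-methylbut-2-en-1-yl)-2,4-dioxabicyclo[4.2.1]non-7-ene (cyclic orthoacetate of 13) | CC(C)=CC[C@@H]1OC(C)(OCC)O[C@H]2C[C@]1(C)C(C)=C2 | intermediate
15 | 6,7-dimethyl-3-methylidene-5-(3-methylbut-2-en-1-yl)-2,4-dioxabicyclo[4.2.1]non-7-ene (cyclic ketene acetal) | CC(C)=CC[C@@H]1OC(=C)O[C@H]2C[C@]1(C)C(C)=C2 | intermediate
16 | (1S,4aS,7aR)-4a,7a-dimethyl-1-(3-methylbut-2-en-1-yl)-4,4a,7,7a-tetrahydrocyclopenta[c]pyran-3(1H)-one (cis-fused) | CC(C)=CC[C@@H]1OC(=O)C[C@@]2(C)C=CC[C@@]12C | intermediate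
17 | (1S,4aR,7aR)-4a,7a-dimethyl-1-(3-methylbut-2-en-1-yl)hexahydrocyclopenta[c]pyran-3(1H)-one (cis-fused) | CC(C)=CC[C@@H]1OC(=O)C[C@@]2(C)CCC[C@@]12C | intermediate
18 | 4-methoxy-2-methylphenol | COc1ccc(O)c(C)c1 | starting material
19 | 2-bromo-4-methoxy-6-methylphenol | COc1cc(C)c(O)c(Br)c1 | intermediate
20 | 1-bromo-2,5-dimethoxy-3-methylbenzene | COc1cc(C)c(OC)c(Br)c1 | intermediate
21 | 2-methyl-2-vinyloxirane (isoprene monoxide, racemic) | CC1(C=C)CO1 | starting material
22 | (2,5-dimethoxy-3-methylphenyl)magnesium bromide | COc1cc(C)c(OC)c([Mg]Br)c1 | intermediate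
23 | (2E)-4-(2,5-dimethoxy-3-methylphenyl)-2-methylbut-2-en-1-ol | COc1cc(C)c(OC)c(C/C=C(\C)CO)c1 | intermediate
24 | 1-[(2E)-4-chloro-3-methylbut-2-en-1-yl]-2,5-dimethoxy-3-methylbenzene | COc1cc(C)c(OC)c(C/C=C(\C)CCl)c1 | intermediate
25 | [(2E)-4-(2,5-dimethoxy-3-methylphenyl)-2-methylbut-2-en-1-yl]barium chloride | COc1cc(C)c(OC)c(C/C=C(\C)C[Ba]Cl)c1 | intermediate
26 | (4E)-6-(2,5-dimethoxy-3-methylphenyl)-1-[(1R,2R)-2-[(1S)-1-hydroxy-4-methylpent-3-en-1-yl]-1,2-dimethylcyclopentyl]-4-methylhex-4-en-2-one | CC(C)=CC[C@H](O)[C@]1(C)CCC[C@]1(C)CC(=O)C/C(C)=C/Cc1cc(OC)cc(C)c1OC | intermediate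
27 | 1-[(1R,2R)-2-[(3E)-5-(2,5-dimethoxy-3-methylphenyl)-3-methyl-2-oxopent-3-en-1-yl]-1,2-dimethylcyclopentyl]-4-methylpent-3-en-1-one | CC(C)=CCC(=O)[C@]1(C)CCC[C@]1(C)CC(=O)C/C(C)=C/Cc1cc(OC)cc(C)c1OC | intermediate
28 | 2-[(2E)-5-[(1R,2R)-1,2-dimethyl-2-(4-methylpent-3-enoyl)cyclopentyl]-3-methyl-4-oxopent-2-en-1-yl]-6-methylcyclohexa-2,5-diene-1,4-dione | CC(C)=CCC(=O)[C@]1(C)CCC[C@]1(C)CC(=O)C/C(C)=C/CC1=CC(=O)C=C(C)C1=O | intermediate
29 | 1-[(1R,2R)-2-[(3E)-5-(2,5-dihydroxy-3-methylphenyl)-3-methyl-2-oxopent-3-en-1-yl]-1,2-dimethylcyclopentyl]-4-methylpent-3-en-1-one | CC(C)=CCC(=O)[C@]1(C)CCC[C@]1(C)CC(=O)C/C(C)=C/Cc1cc(O)cc(C)c1O | target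

## Step count and risks

Total step count: 19. Longest linear sequence: 15 (steps 1–12, then 17–19).

**Three steps most likely to fail**

Step 11 (Claisen creating the second quaternary centre next to the first). The fallback sets out from 13. Acetic anhydride/pyridine at 0 °C acylates only the unhindered ring carbinol and gives the ring monoacetate F1. Ireland–Claisen rearrangement through its silyl ketene acetal (LDA 3 equiv, TMSCl, THF, −78 → 50 °C, the side-chain OH carried as its TMS ether) and acidic work-up give the hydroxy acid F2. This is closed with PPTS in warm toluene and comes back to the route at 16. The approach changes from a thermal, acid-catalysed orthoester cascade to a low-temperature enolate rearrangement with a separate lactonisation.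

Step 17 (α-selective single addition of the allylbarium to the lactone; risks are enolisation, double addition and E/Z leakage). The fallback sets out from 24 and 17. Sodium benzenesulfinate in DMF converts 24 into the allylic sulfone F3. Its lithio derivative (n-BuLi, THF, −78 °C) can only attack through the sulfonyl-bearing carbon and acylates lactone 17 once, giving the β-keto sulfone F4. SmI2 in THF/MeOH at −78 °C removes the sulfonyl group, coming back at 26.

Step 10 (facial selectivity of the enone reduction, which relays the stereochemistry to the Claisen). The fallback sets out from 12. If the reduction delivers mainly the trans-diol F5, its unhindered allylic carbinol is inverted by a Mitsunobu reaction (4-nitrobenzoic acid, PPh3, DIAD; the neopentyl-type side-chain OH does not react) to the cis 4-nitrobenzoate F6. Methanolysis with K2CO3/MeOH comes back at 13.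

Further compounds
F1 | step 11 | (1S,4R)-4-[(1S)-1-hydroxy-4-methylpent-3-en-1-yl]-3,4-dimethylcyclopent-2-en-1-yl acetate | CC(C)=CC[C@H](O)[C@]1(C)C[C@H](OC(C)=O)C=C1C
F2 | step 11 | 2-[(1S,5R)-5-[(1S)-1-hydroxy-4-methylpent-3-en-1-yl]-1,5-dimethylcyclopent-2-en-1-yl]acetic acid | CC(C)=CC[C@H](O)[C@]1(C)CC=C[C@]1(C)CC(=O)O
F3 | step 17 | 1-[(2E)-4-(benzenesulfonyl)-3-methylbut-2-en-1-yl]-2,5-dimethoxy-3-methylbenzene | COc1cc(C)c(OC)c(C/C=C(\C)CS(=O)(=O)c2ccccc2)c1
F4 | step 17 | (4E)-3-(benzenesulfonyl)-6-(2,5-dimethoxy-3-methylphenyl)-1-[(1R,2R)-2-[(1S)-1-hydroxy-4-methylpent-3-en-1-yl]-1,2-dimethylcyclopentyl]-4-methylhex-4-en-2-one | CC(C)=CC[C@H](O)[C@]1(C)CCC[C@]1(C)CC(=O)C(/C(C)=C/Cc1cc(OC)cc(C)c1OC)S(=O)(=O)c1ccccc1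
F5 | step 10 | (1R,4R)-4-[(1S)-1-hydroxy-4-methylpent-3-en-1-yl]-3,4-dimethylcyclopent-2-en-1-ol (ring OH trans to the side chain) | CC(C)=CC[C@H](O)[C@]1(C)C[C@@H](O)C=C1C
F6 | step 10 | (1S,4R)-4-[(1S)-1-hydroxy-4-methylpent-3-en-1-yl]-3,4-dimethylcyclopent-2-en-1-yl 4-nitrobenzoate | CC(C)=CC[C@H](O)[C@]1(C)C[C@H](OC(=O)c2ccc(cc2)[N+](=O)[O-])C=C1C
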